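**Retrosynthetic overview**
1. Target 22 ← global desilylation ← enone by Saegusa–Ito desaturation of a saturated ketone; the Z-alkene ← Lindlar reduction of a chain alkyne that is kept until after the osmylation.
2. cis-5,6-Diol ← OsO4 dihydroxylation of a 2-alkyl-4-silyloxycyclohex-2-enone, anti to the C4–OTBS group (C4 controls C5 and C6).
3. Ring–chain bond (key coupling) ← B-alkyl Suzuki–Miyaura coupling of (S)-2-iodo-4-silyloxycyclohex-2-enone 4 with the 9-BBN borane of henicos-1-en-12-yne 15.
4. Iodoenone 4 ← 4-hydroxycyclohexanone (silylation, new enantioselective desymmetrising Pd dehydrogenation, α-iodination). Enyne 15 ← oct-1-ene, sodium acetylide, 5-bromopent-1-ene and 1-bromo-6-chlorohexane.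
5. Rings: the only ring is bought with compound 1; no ring is formed in the route.

Assumption: the sense of induction of the chiral ligand in step 2 (and of the chiral base in its fallback) cannot be fixed on paper; the antipode that gives the (S)-enone 3 is used.

**Route**

Step 1
Reactants: 1 4-hydroxycyclohexan-1-one
Product: 2 4-[(tert-butyldimethylsilyl)oxy]cyclohexan-1-one
Conditions: TBSCl, imidazole, DMF, rt
Reagents that add atoms: tert-butyldimethylsilyl chloride (CC(C)(C)[Si](C)(C)Cl)
Why: Imidazole-promoted silyl ether formation on a secondary alcohol; 2 is achiral (mirror plane through C1 and C4).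

Step 2
Reactants: 2 4-[(tert-butyldimethylsilyl)oxy]cyclohexan-1-one
Product: 3 (S)-4-[(tert-butyldimethylsilyl)oxy]cyclohex-2-en-1-one
Conditions: Pd(OCOCF3)2 (5 mol %), C2-symmetric 1,2-bis(tert-butylsulfinyl)benzene (6 mol %, using the enantiomer that gives 3), O2 (1 atm), EtOAc/AcOH (4:1), 50 °C
Reagents that add atoms: none
Why: Proposed new method: an enantioselective desymmetrising aerobic α,β-dehydrogenation (C–H activation) in which a C2-symmetric chiral bis-sulfoxide takes the place of the two dimethyl sulfoxide ligands of the known achiral Pd(DMSO)2(OCOCF3)2/O2 ketone dehydrogenation catalyst; carboxylate-assisted α-C–H palladation of the O-bound ketone is turnover-limiting and irreversible, so the chiral pocket picks one of the two enantiotopic axial α-hydrogens (OTBS equatorial), β-hydride elimination then puts the C=C bond on that arm and makes C4 (S), O2 reoxidises the zerovalent palladium, and sulfoxide ligation holds back the second dehydrogenation to the phenol; the closest known reaction types are the achiral divalent-palladium/O2 dehydrogenation of cyclohexanones and the chiral lithium amide desymmetrisation of 4-substituted cyclohexanones.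

Step 3
Reactants: 3 (S)-4-[(tert-butyldimethylsilyl)oxy]cyclohex-2-en-1-one
Product: 4 (S)-4-[(tert-butyldimethylsilyl)oxy]-2-iodocyclohex-2-en-1-one
Conditions: I2, pyridine/CH2Cl2, 0 °C → rt
Reagents that add atoms: iodine ([I][I])
Why: Johnson α-iodination of an enone (conjugate addition of pyridine, iodination of the enolate, E1cB loss of pyridine); C4 is not touched.

Step 4
Reactants: 5 oct-1-ene
Product: 6 1-bromooctane
Conditions: HBr (gas), (PhCO2)2 (2 mol %), hexane, 0 °C
Reagents that add atoms: hydrogen bromide (Br)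
Why: Radical-chain anti-Markovnikov hydrobromination (Kharasch peroxide effect); the bromine atom adds to the terminal carbon.

Step 5
Reactants: 6 1-bromooctane; 7 sodium acetylide (NaC≡CH)
Product: 8 dec-1-yne
Conditions: DMSO/THF, rt
Reagents that add atoms: none
Why: SN2 alkylation of an acetylide with an unhindered primary bromide.

Step 6
Reactants: 9 5-bromopent-1-ene; 10 1-bromo-6-chlorohexane
Product: 12 11-chloroundec-1-ene, via pent-4-enylmagnesium bromide 11 (not isolated)
Conditions: Mg, THF, rt; then 10, Li2CuCl4 (3 mol %), THF, −10 °C → rt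
Reagents that add atoms: none
Why: Kochi-type copper-catalysed sp3–sp3 coupling of a Grignard reagent; the C–Br bond of 10 reacts and the C–Cl bond is left, which avoids double coupling.

Step 7
Reactants: 12 11-chloroundec-1-ene
Product: 13 11-iodoundec-1-ene
Conditions: NaI, acetone, reflux
Reagents that add atoms: sodium iodide ([Na+].[I-])
Why: Finkelstein halide exchange driven by precipitation of NaCl; the iodide is the better electrophile for step 8.

Step 8
Reactants: 8 dec-1-yne; 13 11-iodoundec-1-ene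
Product: 15 henicos-1-en-12-yne, via lithium dec-1-yn-1-ide 14 (not isolated)
Conditions: n-BuLi, THF, −78 °C; then 13, DMPU, −78 °C → rt
Reagents that add atoms: none
Why: SN2 alkylation of a lithium acetylide with a primary iodide in a dipolar co-solvent.

Step 9
Reactants: 15 henicos-1-en-12-yne; 4 (S)-4-[(tert-butyldimethylsilyl)oxy]-2-iodocyclohex-2-en-1-one
Product: 17 (S)-4-[(tert-butyldimethylsilyl)oxy]-2-(henicos-12-yn-1-yl)cyclohex-2-en-1-one, via B-(henicos-12-yn-1-yl)-9-borabicyclo[3.3.1]nonane 16 (not isolated)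
Conditions: 9-BBN-H (1.05 equiv), THF, 0 °C → rt; then 4, PdCl2(dppf) (5 mol %), AsPh3 (5 mol %), Cs2CO3, DMF/THF/H2O, rt
Reagents that add atoms: none
Why: 9-BBN-H hydroborates the terminal alkene anti-Markovnikov much faster than the internal alkyne, and the B-alkyl Suzuki–Miyaura coupling with the α-iodoenone then forms the ring–chain sp2–sp3 bond under mild base; C4 is not touched.

Step 10
Reactants: 17 (S)-4-[(tert-butyldimethylsilyl)oxy]-2-(henicos-12-yn-1-yl)cyclohex-2-en-1-one
Product: 18 (2R,3R,4S)-4-[(tert-butyldimethylsilyl)oxy]-2-(henicos-12-yn-1-yl)-2,3-dihydroxycyclohexan-1-one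
Conditions: K2OsO2(OH)4 (5 mol %), NMO, citric acid, THF/t-BuOH/H2O, rt
Reagents that add atoms: N-methylmorpholine N-oxide (C[N+]1([O-])CCOCC1); water (O)
Why: Upjohn syn-dihydroxylation in which OsO4 adds to the enone face anti to the allylic OTBS group (Kishi's rule), setting C2 (R) and C3 (R) cis to each other and trans to the C4 oxygen, while the internal alkyne is inert to OsO4 and citric acid speeds turnover for the electron-poor alkene.

Step 11
Reactants: 18 (2R,3R,4S)-4-[(tert-butyldimethylsilyl)oxy]-2-(henicos-12-yn-1-yl)-2,3-dihydroxycyclohexan-1-one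
Product: 19 (2R,3R,4S)-4-[(tert-butyldimethylsilyl)oxy]-2-[(12Z)-henicos-12-en-1-yl]-2,3-dihydroxycyclohexan-1-one
Conditions: H2 (1 atm), Pd/CaCO3 poisoned with Pb(OAc)2, quinoline, EtOAc, rt
Reagents that add atoms: none
Why: Lindlar semihydrogenation delivers H2 syn on the poisoned palladium surface and gives the Z-alkene; no other reducible alkene is present at this stage.

Step 12
Reactants: 19 (2R,3R,4S)-4-[(tert-butyldimethylsilyl)oxy]-2-[(12Z)-henicos-12-en-1-yl]-2,3-dihydroxycyclohexan-1-one
Product: 21 (4S,5R,6R)-4-[(tert-butyldimethylsilyl)oxy]-6-[(12Z)-henicos-12-en-1-yl]-5,6-bis[(trimethylsilyl)oxy]cyclohex-2-en-1-one, via tris-TMS enol ether 20 (not isolated)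
Conditions: TMSOTf (3.5 equiv), Et3N (5 equiv), CH2Cl2, 0 °C; then Pd(OAc)2 (1.1 equiv), MeCN, rt
Reagents that add atoms: trimethylsilyl trifluoromethanesulfonate (C[Si](C)(C)OS(=O)(=O)C(F)(F)F)
Why: Soft enolisation with silylation caps both hydroxyls and gives the only possible enol ether (C2 carries no hydrogen), and Saegusa–Ito oxidation (C-palladation at C6, β-hydride elimination from C5) then gives the enone without touching the stereocentres.

Step 13
Reactants: 21 (4S,5R,6R)-4-[(tert-butyldimethylsilyl)oxy]-6-[(12Z)-henicos-12-en-1-yl]-5,6-bis[(trimethylsilyl)oxy]cyclohex-2-en-1-one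
Product: 22 (4S,5R,6R)-4,5,6-trihydroxy-6-[(12Z)-henicos-12-en-1-yl]cyclohex-2-en-1-one
Conditions: HF·pyridine, pyridine, THF, 0 °C → rt
Reagents that add atoms: none
Why: Fluoride-driven global desilylation (Si–F bond formation) under buffered, weakly acidic conditions removes the two TMS ethers and the TBS ether without the base that could cause retro-aldol cleavage or elimination.

**Compound list**
1 | 4-hydroxycyclohexan-1-one | O=C1CCC(O)CC1 | starting material
2 | 4-[(tert-butyldimethylsilyl)oxy]cyclohexan-1-one | O=C1CCC(O[Si](C)(C)C(C)(C)C)CC1 | intermediate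
3 | (S)-4-[(tert-butyldimethylsilyl)oxy]cyclohex-2-en-1-one | O=C1C=C[C@@H](O[Si](C)(C)C(C)(C)C)CC1 | intermediate
4 | (S)-4-[(tert-butyldimethylsilyl)oxy]-2-iodocyclohex-2-en-1-one | IC1=C[C@@H](O[Si](C)(C)C(C)(C)C)CCC1=O | intermediate
5 | oct-1-ene | C=CCCCCCC | starting material
6 | 1-bromooctane | BrCCCCCCCC | intermediate
7 | sodium acetylide | [Na+].[C-]#C | starting material
8 | dec-1-yne | C#CCCCCCCCC | intermediate
9 | 5-bromopent-1-ene | C=CCCCBr | starting material
10 | 1-bromo-6-chlorohexane | ClCCCCCCBr | starting material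
11 | pent-4-enylmagnesium bromide | C=CCCC[Mg]Br | intermediate
12 | 11-chloroundec-1-ene | C=CCCCCCCCCCCl | intermediate
13 | 11-iodoundec-1-ene | C=CCCCCCCCCCI | intermediate
14 | lithium dec-1-yn-1-ide | [Li]C#CCCCCCCCC | intermediate
15 | henicos-1-en-12-yne | C=CCCCCCCCCCC#CCCCCCCCC | intermediate
16 | B-(henicos-12-yn-1-yl)-9-borabicyclo[3.3.1]nonane | CCCCCCCCC#CCCCCCCCCCCCB1C2CCCC1CCC2 | intermediate
17 | (S)-4-[(tert-butyldimethylsilyl)oxy]-2-(henicos-12-yn-1-yl)cyclohex-2-en-1-one | CCCCCCCCC#CCCCCCCCCCCCC1=C[C@@H](O[Si](C)(C)C(C)(C)C)CCC1=O | intermediate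
18 | (2R,3R,4S)-4-[(tert-butyldimethylsilyl)oxy]-2-(henicos-12-yn-1-yl)-2,3-dihydroxycyclohexan-1-one | CCCCCCCCC#CCCCCCCCCCCC[C@]1(O)C(=O)CC[C@H](O[Si](C)(C)C(C)(C)C)[C@H]1O | intermediate
19 | (2R,3R,4S)-4-[(tert-butyldimethylsilyl)oxy]-2-[(12Z)-henicos-12-en-1-yl]-2,3-dihydroxycyclohexan-1-one | CCCCCCCC/C=C\CCCCCCCCCCC[C@]1(O)C(=O)CC[C@H](O[Si](C)(C)C(C)(C)C)[C@H]1O | intermediate
20 | (4S,5R,6R)-4-[(tert-butyldimethylsilyl)oxy]-6-[(12Z)-henicos-12-en-1-yl]-1,5,6-tris[(trimethylsilyl)oxy]cyclohex-1-ene | CCCCCCCC/C=C\CCCCCCCCCCC[C@]1(O[Si](C)(C)C)C(O[Si](C)(C)C)=CC[C@H](O[Si](C)(C)C(C)(C)C)[C@H]1O[Si](C)(C)C | intermediate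
21 | (4S,5R,6R)-4-[(tert-butyldimethylsilyl)oxy]-6-[(12Z)-henicos-12-en-1-yl]-5,6-bis[(trimethylsilyl)oxy]cyclohex-2-en-1-one | CCCCCCCC/C=C\CCCCCCCCCCC[C@]1(O[Si](C)(C)C)C(=O)C=C[C@H](O[Si](C)(C)C(C)(C)C)[C@H]1O[Si](C)(C)C | intermediate
22 | (4S,5R,6R)-4,5,6-trihydroxy-6-[(12Z)-henicos-12-en-1-yl]cyclohex-2-en-1-one | CCCCCCCC/C=C\CCCCCCCCCCC[C@]1(O)C(=O)C=C[C@H](O)[C@H]1O | target

**Step count and risk**
Total steps: 13. Longest linear sequence: 8 steps (1, 2, 3, 9, 10, 11, 12, 13; the chain lines 4, 5, 8 and 6, 7, 8 into step 9 are equally long).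

The three steps most likely to fail are steps 2, 10 and 12.

Step 2 (new reaction; risks are low enantioselectivity and over-oxidation to the phenol). The fallback sets out from 2 and comes back at 3, and uses known chemistry. Compound 2 is deprotonated with the chiral base lithium bis[(R)-1-phenylethyl]amide, LiN[CH(CH3)C6H5]2, with TMSCl present as internal quench (THF, −100 °C). This gives the enantio-enriched silyl enol ether tert-butyldimethyl{[(1S)-4-(trimethylsilyloxy)cyclohex-3-en-1-yl]oxy}silane F1. Saegusa–Ito oxidation of the enol ether (Pd(OAc)2, MeCN, rt) then gives 3.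

Step 10 (risks are slow osmylation of the electron-poor trisubstituted enone and erosion of facial selectivity). The fallback sets out from 17 and comes back at 18; it masks the carbonyl so that the alkene is no longer electron-poor. Noyori ketalisation of 17 (1,2-bis(trimethylsilyloxy)ethane, TMSOTf cat., CH2Cl2, −78 °C, double bond stays in place) gives the dioxolane tert-butyl{[(8S)-6-(henicos-12-yn-1-yl)-1,4-dioxaspiro[4.5]dec-6-en-8-yl]oxy}dimethylsilane F2. Upjohn dihydroxylation of this allylic ketal (K2OsO2(OH)4 cat., NMO, acetone/H2O), again anti to the OTBS group, gives (6R,7R,8S)-8-[(tert-butyldimethylsilyl)oxy]-6-(henicos-12-yn-1-yl)-1,4-dioxaspiro[4.5]decane-6,7-diol F3. Mild hydrolysis of the dioxolane (PPTS, wet acetone, 50 °C) gives 18.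

Step 12 (risks are incomplete palladium-mediated oxidation and Z/E isomerisation of the chain alkene by palladium hydride). The fallback sets out from 20 and comes back at 21; it replaces β-hydride elimination by selenoxide syn-elimination. The silyl enol ether 20 is treated with PhSeCl (1.0 equiv, CH2Cl2, −78 °C) to give the α-selanyl ketone (2R,3R,4S)-4-[(tert-butyldimethylsilyl)oxy]-2-[(12Z)-henicos-12-en-1-yl]-6-(phenylselanyl)-2,3-bis[(trimethylsilyl)oxy]cyclohexan-1-one F4 (C6 epimers). Oxidation (H2O2, pyridine, CH2Cl2, 0 °C) gives the selenoxide (2R,3R,4S)-4-[(tert-butyldimethylsilyl)oxy]-2-[(12Z)-henicos-12-en-1-yl]-6-(phenylseleninyl)-2,3-bis[(trimethylsilyl)oxy]cyclohexan-1-one F5, which eliminates in the flask to 21.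

**Further compounds**
F1 | step 2 | tert-butyldimethyl{[(1S)-4-(trimethylsilyloxy)cyclohex-3-en-1-yl]oxy}silane | C[Si](C)(C)OC1=CC[C@@H](O[Si](C)(C)C(C)(C)C)CC1
F2 | step 10 | tert-butyl{[(8S)-6-(henicos-12-yn-1-yl)-1,4-dioxaspiro[4.5]dec-6-en-8-yl]oxy}dimethylsilane | CCCCCCCCC#CCCCCCCCCCCCC1=C[C@@H](O[Si](C)(C)C(C)(C)C)CCC12OCCO2
F3 | step 10 | (6R,7R,8S)-8-[(tert-butyldimethylsilyl)oxy]-6-(henicos-12-yn-1-yl)-1,4-dioxaspiro[4.5]decane-6,7-diol | CCCCCCCCC#CCCCCCCCCCCC[C@]1(O)C2(OCCO2)CC[C@H](O[Si](C)(C)C(C)(C)C)[C@H]1O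
F4 | step 12 | (2R,3R,4S)-4-[(tert-butyldimethylsilyl)oxy]-2-[(12Z)-henicos-12-en-1-yl]-6-(phenylselanyl)-2,3-bis[(trimethylsilyl)oxy]cyclohexan-1-one | CCCCCCCC/C=C\CCCCCCCCCCC[C@]1(O[Si](C)(C)C)C(=O)C([Se]c2ccccc2)C[C@H](O[Si](C)(C)C(C)(C)C)[C@H]1O[Si](C)(C)C
F5 | step 12 | (2R,3R,4S)-4-[(tert-butyldimethylsilyl)oxy]-2-[(12Z)-henicos-12-en-1-yl]-6-(phenylseleninyl)-2,3-bis[(trimethylsilyl)oxy]cyclohexan-1-one | CCCCCCCC/C=C\CCCCCCCCCCC[C@]1(O[Si](C)(C)C)C(=O)C([Se](=O)c2ccccc2)C[C@H](O[Si](C)(C)C(C)(C)C)[C@H]1O[Si](C)(C)C
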